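Retrosynthesis: once the protecting groups are off, the C6'–C7' bond between ring B and the polyenyne is cut first. Next comes C6–C7 at ring A, then the C11=C12 and C11'=C12' olefins of a symmetrical C22 heptaenediyne (C10 dialdehyde plus two C6 enynyl phosphonium units).
Enabling feature: in ring B the triad C6'=C5'–C4'(OH) is the 1,3-transposed form of a tertiary ethynyl vinyl carbinol at C6', and O3' sits next to C4'. C6' can therefore be the carbonyl carbon of a 2,6,6-trimethylcyclohex-2-enone, and O3', armed as a tert-butyl carbonate, can deliver the oxygen to C4'.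
Forward order: ketoisophorone gives one (S)-4-hydroxy enone that serves both rings (ring A by silylation and reductive triflation, ring B as the Boc carbonate). The C22 diyne comes from a double Wittig reaction and takes up ring A by Sonogashira coupling. Ring B is then joined by acetylide addition, ionization and carbonate capture in one flask, followed by methanolysis and desilylation.
Stereochemistry: a single asymmetric transfer hydrogenation sets C3 and C3'. C4' is relayed from C3' through a temporary cis-fused 1,3-dioxolan-2-one.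
Olefin geometry: C9 and C9' come from the (E)-enynol, C13, C15 and C13' from the dialdehyde, and C11 and C11' from the E-selective tributylphosphonium Wittig reaction.

Key step: step 8

Remark: carotenoid numbering is used (ring A: C1–C6 with O3; ring B: C1'–C6' with O3' and O4'); 1, 7 and 10 are taken to be articles of commerce; the C6' centre of 16 and 17 is written without configuration because it is erased in the same flask.

Step 1
Reactants: 1 ketoisophorone (2,6,6-trimethylcyclohex-2-ene-1,4-dione)
Product: 2 (4S)-4-hydroxy-2,6,6-trimethylcyclohex-2-en-1-one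
Conditions: RuCl[(S,S)-TsDPEN](p-cymene) (cat.), KOt-Bu (cat.), i-PrOH, 20 °C
Reagents that add atoms: none
Why: Asymmetric transfer hydrogenation (Noyori type) should reduce only the unhindered C4 carbonyl, the C1 carbonyl being shielded by the quaternary carbon and the vinylic methyl group, and the (S,S)-ligand, with the enone π system in the place an aryl group usually takes in the transition state, should give the (S)-carbinol, the future C3 of ring A and C3' of ring B.

Step 2
Reactants: 2 (4S)-4-hydroxy-2,6,6-trimethylcyclohex-2-en-1-one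
Product: 3 (4S)-4-[(tert-butyldimethylsilyl)oxy]-2,6,6-trimethylcyclohex-2-en-1-one
Conditions: TBSCl, imidazole, DMF, 20 °C
Reagents that add atoms: tert-butyldimethylsilyl chloride CC(C)(C)[Si](C)(C)Cl
Why: Imidazole-promoted silyl ether formation on a secondary alcohol touches neither the stereocentre nor the enone.

Step 3
Reactants: 3 (4S)-4-[(tert-butyldimethylsilyl)oxy]-2,6,6-trimethylcyclohex-2-en-1-one
Product: 5 (4R)-4-[(tert-butyldimethylsilyl)oxy]-2,6,6-trimethylcyclohex-1-en-1-yl trifluoromethanesulfonate (ring A triflate), via lithium enolate 4 (not isolated)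
Conditions: LiBH(s-Bu)3, THF, −78 °C; then PhNTf2, −78 to 0 °C
Reagents that add atoms: N-phenylbis(trifluoromethanesulfonimide) O=S(=O)(C(F)(F)F)N(c1ccccc1)S(=O)(=O)C(F)(F)F
Why: Conjugate reduction with enolate trapping: the bulky borohydride cannot reach the carbonyl next to the quaternary carbon and adds hydride to the unsubstituted β-carbon, and the enolate, fixed in place because the other α-carbon bears no hydrogen, is O-sulfonylated to the tetrasubstituted enol triflate with the silyloxy stereocentre untouched.

Step 4
Reactants: 2 (4S)-4-hydroxy-2,6,6-trimethylcyclohex-2-en-1-one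
Product: 6 tert-butyl (1S)-3,5,5-trimethyl-4-oxocyclohex-2-en-1-yl carbonate (ring B enone)
Conditions: Boc2O, DMAP (cat.), CH2Cl2, 0 to 20 °C
Reagents that add atoms: di-tert-butyl dicarbonate CC(C)(C)OC(=O)OC(=O)OC(C)(C)C
Why: DMAP-catalysed O-acylation (mixed carbonate formation) arms O3' with the internal nucleophile of step 8 under conditions too mild to enolize the γ-position, so the stereocentre is kept.

Step 5
Reactants: 7 (2E)-3-methylpent-2-en-4-yn-1-ol
Product: 9 tributyl[(2E)-3-methylpent-2-en-4-yn-1-yl]phosphonium bromide, via allylic bromide 8 (not isolated)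
Conditions: PBr3, Et2O, −10 °C; washed and dried solution, then PBu3, toluene, 20 °C
Reagents that add atoms: phosphorus tribromide BrP(Br)Br; tributylphosphine CCCCP(CCCC)CCCC
Why: SN2 bromination of the primary allylic alcohol and quaternization of PBu3 (phosphonium salt formation) both act at the CH2 group and leave the E double bond and the terminal alkyne as they are.

Step 6
Reactants: 9 tributyl[(2E)-3-methylpent-2-en-4-yn-1-yl]phosphonium bromide (two equivalents); 10 (2E,4E,6E)-2,7-dimethylocta-2,4,6-trienedial (C10 dialdehyde)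
Product: 13 (3E,5E,7E,9E,11E,13E,15E)-3,7,12,16-tetramethyloctadeca-3,5,7,9,11,13,15-heptaene-1,17-diyne (C22 diyne; C7 to C7'), via phosphonium ylide 11 (not isolated), via C16 pentaenynal 12 (not isolated)
Conditions: NaOMe, CH2Cl2, 0 to 20 °C, dark; crystallization
Reagents that add atoms: none
Why: Twofold Wittig olefination forms C11=C12 and C11'=C12', allylic trialkylphosphonium ylides being known to favour E-olefins and NaOMe being strong enough for the salt but not for the alkyne C–H, and the symmetrical all-E hydrocarbon should be purified by crystallization.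

Step 7
Reactants: 5 ring A triflate; 13 C22 diyne (threefold excess)
Product: 14 C31 polyenyne (ring A silyl ether joined through C6–C7≡C8 to the all-E chain that ends in the free C8'≡C7'–H alkyne)
Conditions: Pd(PPh3)4 (cat.), CuI (cat.), i-Pr2NH, DMF/THF, 25 to 40 °C, argon, dark
Reagents that add atoms: none
Why: Sonogashira coupling of a cyclohexenyl triflate with a terminal enyne, a reaction type with close precedent for this ring, forms C6–C7, and the excess of symmetrical diyne, recovered by chromatography, should hold the reaction at one coupling.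

Step 8
Reactants: 14 C31 polyenyne; 6 ring B enone (tert-butyl carbonate)
Product: 18 C40 3-silyl ether 3',4'-cyclic carbonate, via lithium acetylide 15 (not isolated), via lithium alkoxide 16 (not isolated), via tertiary trifluoroacetate 17 (not isolated)
Conditions: 14, n-BuLi, THF, −78 °C; 6, LaCl3·2LiCl, −78 to −40 °C; then 2,6-lutidine, (CF3CO)2O, −78 to 0 °C, dark
Reagents that add atoms: none
Why: Proposed new method: lithium acetylide 15 adds 1,2 to the C6' carbonyl of 6 (LaCl3·2LiCl activates this hindered ketone so that the carbonate is left alone), alkoxide 16 is trifluoroacetylated in the flask, and ester 17, which is tertiary, allylic, propargylic and conjugated with the polyene, should ionize below 0 °C to a C4'–C5'–C6' allyl cation that the carbonyl oxygen of the C3' tert-butyl carbonate captures at C4', whereupon loss of 2-methylpropene makes the capture irreversible. The closest known reaction types are the addition of acetylides to 2,6,6-trimethylcyclohex-2-enones, the allylic rearrangement of ethynyl vinyl carbinols to conjugated enynols (the way compounds such as 7 are made) and the cyclization of tert-butyl carbonates onto halonium ions, activated epoxides and allyl cations; their union in one flask on a polyenyne is what is new. The 1,3-dioxolan-2-one closes in the 5-exo-trig mode on the C4'=C5' bond while the double bond moves to C5'=C6' (SN1' or anti-SN2'). C4' is controlled by C3': the O–C(=O) tether reaches only the ring face that bears O3', so the bicycle is cis-fused and C4' becomes R, while the configuration made at C6' in the addition is erased and needs no control. The step needs 1,2- over 1,4-addition (hard acetylide), ketone over carbonate (low temperature and lanthanum activation) and capture at C4' rather than at C8' or along the chain, which is secured because attack of trifluoroacetate at those sites is reversible whereas only the tethered carbonate at C4' can end the sequence. 2,6-Lutidine keeps the medium free of strong acid, so that the E-olefins, the silyl ether and the new allylic C4'–O bond should persist.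

Step 9
Reactants: 18 C40 3-silyl ether 3',4'-cyclic carbonate
Product: 19 C40 3-silyl ether 3',4'-cis-diol
Conditions: K2CO3 (cat.), MeOH/THF, 0 to 20 °C, dark
Reagents that add atoms: none
Why: Base-catalysed transesterification (methanolysis) of the strained five-membered carbonate breaks only acyl–oxygen bonds, so C3' and C4' keep their configuration and the silyl ether and polyenyne are unaffected.

Step 10
Reactants: 19 C40 3-silyl ether 3',4'-cis-diol
Product: 20 (all-E,3R,3'S,4'R)-7,8,7',8'-tetradehydro-β,β-carotene-3,3',4'-triol (target)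
Conditions: n-Bu4NF, THF, 0 to 20 °C, dark
Reagents that add atoms: none
Why: Fluoride-induced cleavage of the silyl ether under non-acidic conditions spares the ionizable allylic C4'–OH group and the E-polyenyne and should give the target.

Compound list
1 | ketoisophorone (2,6,6-trimethylcyclohex-2-ene-1,4-dione) | CC1=CC(=O)CC(C)(C)C1=O | starting material
2 | (4S)-4-hydroxy-2,6,6-trimethylcyclohex-2-en-1-one | CC1=C[C@@H](O)CC(C)(C)C1=O | intermediate
3 | (4S)-4-[(tert-butyldimethylsilyl)oxy]-2,6,6-trimethylcyclohex-2-en-1-one | CC1=C[C@@H](O[Si](C)(C)C(C)(C)C)CC(C)(C)C1=O | intermediate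
4 | lithium (4R)-4-[(tert-butyldimethylsilyl)oxy]-2,6,6-trimethylcyclohex-1-en-1-olate | CC1=C([O-])C(C)(C)C[C@H](O[Si](C)(C)C(C)(C)C)C1.[Li+] | intermediate
5 | (4R)-4-[(tert-butyldimethylsilyl)oxy]-2,6,6-trimethylcyclohex-1-en-1-yl trifluoromethanesulfonate | CC1=C(OS(=O)(=O)C(F)(F)F)C(C)(C)C[C@H](O[Si](C)(C)C(C)(C)C)C1 | intermediate
6 | tert-butyl (1S)-3,5,5-trimethyl-4-oxocyclohex-2-en-1-yl carbonate | CC1=C[C@@H](OC(=O)OC(C)(C)C)CC(C)(C)C1=O | intermediate
7 | (2E)-3-methylpent-2-en-4-yn-1-ol | C#C/C(C)=C/CO | starting material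
8 | (3E)-5-bromo-3-methylpent-3-en-1-yne | C#C/C(C)=C/CBr | intermediate
9 | tributyl[(2E)-3-methylpent-2-en-4-yn-1-yl]phosphonium bromide | C#C/C(C)=C/C[P+](CCCC)(CCCC)CCCC.[Br-] | intermediate
10 | (2E,4E,6E)-2,7-dimethylocta-2,4,6-trienedial | O=C/C(C)=C/C=C/C=C(C)/C=O | starting material
11 | tributylphosphonium (2E)-3-methylpent-2-en-4-yn-1-ylide | C#C/C(C)=C/[CH-][P+](CCCC)(CCCC)CCCC | intermediate
12 | (2E,4E,6E,8E,10E)-2,7,11-trimethyltrideca-2,4,6,8,10-pentaen-12-ynal | C#C/C(C)=C/C=C/C(C)=C/C=C/C=C(C)/C=O | intermediate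
13 | (3E,5E,7E,9E,11E,13E,15E)-3,7,12,16-tetramethyloctadeca-3,5,7,9,11,13,15-heptaene-1,17-diyne | C#C/C(C)=C/C=C/C(C)=C/C=C/C=C(C)/C=C/C=C(\C)C#C | intermediate
14 | C31 polyenyne: (3R)-silyloxy ring A, C7≡C8, all-E heptaene chain, terminal C8'≡C7'–H | CC1=C(C#C/C(C)=C/C=C/C(C)=C/C=C/C=C(C)/C=C/C=C(\C)C#C)C(C)(C)C[C@H](O[Si](C)(C)C(C)(C)C)C1 | intermediate
15 | lithium acetylide of 14 (Li on C7') | CC1=C(C#C/C(C)=C/C=C/C(C)=C/C=C/C=C(C)/C=C/C=C(\C)C#C[Li])C(C)(C)C[C@H](O[Si](C)(C)C(C)(C)C)C1 | intermediate
16 | lithium alkoxide of the C6' tertiary carbinol (C4'=C5' olefin, (3'S)-OBoc, C6' epimers) | CC1=C(C#C/C(C)=C/C=C/C(C)=C/C=C/C=C(C)/C=C/C=C(\C)C#CC2([O-])C(C)=C[C@@H](OC(=O)OC(C)(C)C)CC2(C)C)C(C)(C)C[C@H](O[Si](C)(C)C(C)(C)C)C1.[Li+] | intermediate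
17 | C6' tertiary trifluoroacetate of the same carbinol (C6' epimers) | CC1=C(C#C/C(C)=C/C=C/C(C)=C/C=C/C=C(C)/C=C/C=C(\C)C#CC2(OC(=O)C(F)(F)F)C(C)=C[C@@H](OC(=O)OC(C)(C)C)CC2(C)C)C(C)(C)C[C@H](O[Si](C)(C)C(C)(C)C)C1 | intermediate
18 | C40 (3R)-silyl ether (3'S,4'R)-cyclic carbonate, cis-fused dioxolanone on ring B | CC1=C(C#C/C(C)=C/C=C/C(C)=C/C=C/C=C(C)/C=C/C=C(\C)C#CC2=C(C)[C@H]3OC(=O)O[C@H]3CC2(C)C)C(C)(C)C[C@H](O[Si](C)(C)C(C)(C)C)C1 | intermediate
19 | C40 (3R)-silyl ether (3'S,4'R)-cis-diol | CC1=C(C#C/C(C)=C/C=C/C(C)=C/C=C/C=C(C)/C=C/C=C(\C)C#CC2=C(C)[C@@H](O)[C@@H](O)CC2(C)C)C(C)(C)C[C@H](O[Si](C)(C)C(C)(C)C)C1 | intermediate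
20 | (all-E,3R,3'S,4'R)-7,8,7',8'-tetradehydro-β,β-carotene-3,3',4'-triol | CC1=C(C#C/C(C)=C/C=C/C(C)=C/C=C/C=C(C)/C=C/C=C(\C)C#CC2=C(C)[C@@H](O)[C@@H](O)CC2(C)C)C(C)(C)C[C@H](O)C1 | target

Total step count: 10. Longest linear sequence: 7 (steps 1, 2, 3, 7, 8, 9, 10).

Steps most likely to fail

Step 8 (bears the label).
- What may go wrong: the acetylide may attack the carbonate or deprotonate the γ-position of 6 instead of adding to the hindered carbonyl. After ionization, the delocalized cation may lose a proton (from C3' or from a chain methyl group) or isomerize its olefins faster than the carbonate closes.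
- Fallback: the polarity at C6' is reversed and the cis-diol is made before the coupling, using known reaction types only. It sets out from 2 and 14 and comes back at 20.
- Phenylboronic acid and a catalytic secondary amine in toluene over molecular sieves should convert 2, by intramolecular oxa-Michael addition of the boronic hemiester on the face of O3', into the cis-fused phenylboronate of the dihydroxy ketone F1 (C5' epimers, erased later).
- Exchange with pinacol frees (3R,4S)-3,4-dihydroxy-2,6,6-trimethylcyclohexanone F2, and TBSOTf with 2,6-lutidine gives the bis-silyl ether F3.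
- KN(SiMe3)2 and PhNTf2 at −78 °C give the ring B enol triflate F4. Sonogashira coupling of F4 with 14 under the conditions of step 7 forms C6'–C7' and gives the C40 tris-silyl ether F5, and n-Bu4NF then gives 20.

Step 7.
- What may go wrong: coupling at both alkyne ends, oxidative dimerization of the alkyne, and slow oxidative addition of the hindered triflate to zerovalent palladium in the presence of a sparingly soluble polyene.
- Fallback: the chain is grown outward from ring A instead of desymmetrizing the diyne. It sets out from 5, 7, 9 and 10 and comes back at 14.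
- Sonogashira coupling of 5 with 7 gives the C15 enynol F6. CBr4 and PPh3 give the C15 allylic bromide F7, and PBu3 gives the C15 tributylphosphonium bromide F8.
- Wittig reaction of F8 with an excess of 10 (NaOMe, CH2Cl2) gives the C25 aldehyde F9. The second formyl group is deactivated by the longer conjugation once the first has reacted, a bias that the two remote alkyne ends of 13 lack.
- Wittig reaction of F9 with 9 then gives 14.

Step 6.
- What may go wrong: Z-olefin formation at C11=C12 and C11'=C12', and loss of the E geometry at C9=C10 by rotation within the delocalized allylic ylide.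
- Fallback: the roles of the carbonyl and ylide partners are exchanged. It sets out from 7 and 10 and comes back at 13.
- NaBH4 reduces 10 to the C10 diol F10, and PPh3·HBr in methanol gives the C10 bis(triphenylphosphonium) dibromide F11. MnO2 oxidizes 7 to (2E)-3-methylpent-2-en-4-ynal F12.
- Twofold Wittig reaction of F11 with F12 (NaOMe, CH2Cl2) gives 13. The ylide now rests on the central triene, whose methyl groups hold its geometry, and the C9=C10 bond stays in the aldehyde partner where it cannot rotate.

Further compounds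
F1 | step 8 | cis-fused 2-phenyl-1,3,2-dioxaborolane of (3R,4S)-3,4-dihydroxy-2,6,6-trimethylcyclohexanone | O=C1C(C)[C@H]2OB(c3ccccc3)O[C@H]2CC1(C)C
F2 | step 8 | (3R,4S)-3,4-dihydroxy-2,6,6-trimethylcyclohexanone | O=C1C(C)[C@@H](O)[C@@H](O)CC1(C)C
F3 | step 8 | (3R,4S)-3,4-bis[(tert-butyldimethylsilyl)oxy]-2,6,6-trimethylcyclohexanone | O=C1C(C)[C@@H](O[Si](C)(C)C(C)(C)C)[C@@H](O[Si](C)(C)C(C)(C)C)CC1(C)C
F4 | step 8 | (3R,4S)-3,4-bis[(tert-butyldimethylsilyl)oxy]-2,6,6-trimethylcyclohex-1-en-1-yl trifluoromethanesulfonate | O=S(=O)(OC1=C(C)[C@@H](O[Si](C)(C)C(C)(C)C)[C@@H](O[Si](C)(C)C(C)(C)C)CC1(C)C)C(F)(F)F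
F5 | step 8 | C40 3,3',4'-tris(tert-butyldimethylsilyl) ether of 20 | CC1=C(C#C/C(C)=C/C=C/C(C)=C/C=C/C=C(C)/C=C/C=C(\C)C#CC2=C(C)[C@@H](O[Si](C)(C)C(C)(C)C)[C@@H](O[Si](C)(C)C(C)(C)C)CC2(C)C)C(C)(C)C[C@H](O[Si](C)(C)C(C)(C)C)C1
F6 | step 7 | (2E)-5-{(4R)-4-[(tert-butyldimethylsilyl)oxy]-2,6,6-trimethylcyclohex-1-en-1-yl}-3-methylpent-2-en-4-yn-1-ol | CC1=C(C#C/C(C)=C/CO)C(C)(C)C[C@H](O[Si](C)(C)C(C)(C)C)C1
F7 | step 7 | C15 allylic bromide derived from F6 | CC1=C(C#C/C(C)=C/CBr)C(C)(C)C[C@H](O[Si](C)(C)C(C)(C)C)C1
F8 | step 7 | C15 tributylphosphonium bromide derived from F7 | CC1=C(C#C/C(C)=C/C[P+](CCCC)(CCCC)CCCC)C(C)(C)C[C@H](O[Si](C)(C)C(C)(C)C)C1.[Br-]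
F9 | step 7 | C25 aldehyde (ring A silyl ether, C7≡C8, all-E chain ending in the C12' formyl group) | CC1=C(C#C/C(C)=C/C=C/C(C)=C/C=C/C=C(C)/C=O)C(C)(C)C[C@H](O[Si](C)(C)C(C)(C)C)C1
F10 | step 6 | (2E,4E,6E)-2,7-dimethylocta-2,4,6-triene-1,8-diol | OC/C(C)=C/C=C/C=C(C)/CO
F11 | step 6 | (2E,4E,6E)-2,7-dimethylocta-2,4,6-triene-1,8-diylbis(triphenylphosphonium) dibromide | [Br-].[Br-].c1ccccc1[P+](c1ccccc1)(c1ccccc1)C/C(C)=C/C=C/C=C(C)/C[P+](c1ccccc1)(c1ccccc1)c1ccccc1
F12 | step 6 | (2E)-3-methylpent-2-en-4-ynal | C#C/C(C)=C/C=O
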